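(The runs come from a simulation on assumed constants; the scatter is artificial.)

**Late readings.** Late in the red run Z lags behind a simple first-order count, and the earlier readings show how far that count reaches.

| flask | D | G | remark | time |
|---|---|---|---|---|
| green | 0.095 M (in portions, 3) | 0.91 mol% | run made earlier; portions every 2.0 min |  |
| red | 0.095 M (in portions, 3) | 6.3 mol% | run made earlier; portions every 2.0 min |  |
| ochre | 0.064 M (in portions, 3) | 2.3 mol% | run made earlier; portions every 2.0 min |  |
| midnight | 0.025 M (in portions, 3) | 1.2 mol% | the portions of D follow each other after 2.0 min, the first at the start | 12 min |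
| autumn | 0.095 M (in portions, 3) | 2.3 mol% | the portions of D follow each other after 4.0 min, the first at the start | 12 min |
| dusk | 0.095 M (in portions, 3) | 6 mol% | the portions of D follow each other after 0.50 min, the first at the start | 12 min |
| winter | 0.15 M (in portions, 3) | 2.3 mol% | the portions of D follow each other after 3.0 min, the first at the start | 12 min |
| summer | 0.095 M (in portions, 3) | 10 mol% | the portions of D follow each other after 2.0 min, the first at the start | 12 min |
| dawn | 0.095 M (in portions, 3) | 2.3 mol% | the portions of D follow each other after 2.0 min, the first at the start | 12 min |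

| green: time / min | green: Z / % | red: time / min | red: Z / % | ochre: time / min | ochre: Z / % |
|---|---|---|---|---|---|
| 0.833 | 1.9 | 0.667 | 6.1 | 1.50 | 4.6 |
| 2.00 | 2.2 | 1.33 | 9.4 | 3.00 | 7.7 |
| 4.00 | 6.1 | 2.50 | 20.0 | 5.00 | 16.6 |
| 6.00 | 11.3 | 4.00 | 34.2 | 6.00 | 23.3 |
| 8.00 | 16.4 | 8.00 | 64.8 | 8.00 | 30.9 |

(readings scatter by 1 percentage point)

- the analysis behind the earlier runs scatters by 1 percentage point, standard deviation

* the flasks put in order of amount of Z, in percent of the D charged, best first, at 12 min (midnight / autumn / dusk / winter / summer / dawn)
* the amount of Z, in percent of the D charged of the flask you put first, at 12 min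
* the amount of Z, in percent of the D charged of the flask you put last, at 12 min

**Bench rule.** Suppose D falls in a pseudo-first-order way, with G held at its charged concentration c_G, the loading times the charge of D. At modest conversion the ages of the 3 portions can be replaced by their mean, t − τ, where τ is the interval between portions. Then Z, as a fraction of the charge, is 1 − exp(−X), with exposure X = k′ c_G (t − τ). The ochre reading at 6.00 min, with the last portion in, gives the turnover constant k′, the loss rate of D per D and per G, as 45.1 M⁻¹ min⁻¹, a reading that carries the scatter.

**Its border.** For red at 8.00 min the exposure is 1.62 and the rule gives 80.2%, but the reading is 64.8%. Z stands there at 0.0616 M, against 0.0149 M in the ochre reading, a ratio of 4.13. Green at 8.00 min holds 0.0156 M of Z and reads a lower k′ of 34.5 M⁻¹ min⁻¹, so the value of k′ spreads between these runs. The rule's percentages are taken here for exposures below red's, with that spread on k′.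

**Own reckoning.** Midnight has c_G = 3.00 × 10⁻⁴ M, so X = 0.135 and Z = 12.6%. That exposure stands below red's 1.62. The exposures at 12 min are summer 4.28, dusk 2.95, winter 1.40, dawn 0.984 and autumn 0.788. This ranking is kept, but summer's rule value of 98.6% is not, as summer's exposure stands above red's.

**The forecast.** It gives summer > dusk > winter > dawn > autumn > midnight, with the first at 87% (80% to 93%) and the last at 13% (10% to 16%). Of red's slowing it says: "I read this as product inhibition". Its top lies well below the rule's summer value.

**The flasks.** The order comes out as summer > dusk > winter > dawn > autumn > midnight, with summer at 87.8% and midnight at 14.6%, both inside the forecast's ranges.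

    D + G → Q (k = 68.4 M⁻¹ min⁻¹)
    Q ⇌ E (K = 73.8, k = 7.90 min⁻¹)
    E ⇌ G + Z (K = 0.0656 M, k = 551 min⁻¹)
    D + G → L (k = 0.537 M⁻¹ min⁻¹)

**The neighbour.** Midnight's Z exceeds the reckoned 12.6%, and read backwards it gives k′ = 52.7 M⁻¹ min⁻¹. The neighbour of midnight, charged with 0.48 mol% of G, has c_G = 1.20 × 10⁻⁴ M. With the ochre k′, its exposure is 0.0541 and its Z 5.27%. The neighbour flask holds Z at 6.18%, which read backwards gives k′ = 53.1 M⁻¹ min⁻¹.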